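## Structural features

The target is a cembrane-type carbocycle: one 14-membered ring (C1–C14) with an acetoxy group on C1, an E-trisubstituted olefin C2=C3 (methyl on C3), a 2-acetoxypropan-2-yl group (C15) on C6, a Z-trisubstituted olefin C8=C9 (methyl on C9) and a trisubstituted oxirane fused across C12–C13 (methyl on C13). It has four stereocentres, C1 (S), C6 (R), C12 (S) and C13 (R). C12 and C13 are adjacent and form a cis-epoxide (C11 and C14 on the same side), C1 is separated from C13 only by C14, and C6 is remote from the other three. The fragile groups are the trisubstituted epoxide (protic and Lewis acids), the secondary allylic acetate at C1 (ionisation, zerovalent palladium) and the tertiary acetate at C15 (elimination, strong bases, hydrides). The two ring olefins have opposite geometry, so one olefination tactic cannot serve both. The real difficulty is to close the 14-membered ring while both geometries and the C1/C12/C13 array stay under control, without any stereochemical relay to C6. The key step exploits the allylic unit C1(O)–C2=C3(CH3)–C4: without the C3 methyl it is the propargylic alcohol unit C1(O)–C2≡C3, a linear segment that a 14-membered ring accepts and that alkyne metathesis can close at C2≡C3 without touching C8=C9. The C1 hydroxyl then directs the return to the E-olefin.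

## Logic of the disconnections

35 ⇒ 34. The C1–O acetyl bond is cut last. An allylic acetate would ionise under zerovalent palladium and could not direct the hydrometalation, so the free alcohol is carried to the end. The forward step must acylate a secondary allylic alcohol without acid, which the epoxide requires.

34 ⇒ 33 ⇒ 32 ⇒ 31. The C3–CH3 bond is cut, then the C3–iodine and C3–silicon bonds, which leads back to a cyclic propargylic alcohol. This turns the E-trisubstituted olefin into an alkyne, which has no geometry. The forward steps must add H and Si anti across C2≡C3 with silicon on C3, and then replace silicon by iodine and iodine by methyl with retention. The C8=C9 olefin, the epoxide and the C15 acetate must survive.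

31 ⇒ 30 ⇒ 29. After the C1 hydroxyl is capped as a silyl ether, the ring bond C2≡C3 is cut, which opens the macrocycle to an acyclic diyne with two propynyl ends. No stereocentre is involved. The forward step must favour ring closure over oligomerisation and must tolerate the epoxide, the ester and the silyl ether. For this reason 29 is designed with methyl caps on both alkynes, no protic group, and the C15 acetate already in place, so that no tertiary acylation is needed next to the epoxide later.

29 ⇒ 27 + 14. The C9–C10 bond between the Z-olefin carbon and a methylene is cut. This divides the chain into two fragments of similar size, each with one propynyl group. The forward sp2–sp3 coupling must retain the Z geometry, hydroborate only the vinyl group of 27 and leave the epoxide intact.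

27 ⇒ 26 ⇒ 25 ⇒ 24. The C10=C11 bond is cut (methylenation of an epoxy aldehyde), then the two C–O bonds of the oxirane. This leads to a Z-allylic alcohol, the only position from which reagent-controlled epoxidation of C12=C13 is possible. The forward epoxidation must override the remote C1 centre on a Z-trisubstituted olefin.

24 ⇒ 23 ⇒ 22 ⇒ 20. The two hydroxyls are differentiated by double silylation and selective release of the primary one. The diol is traced to a dihydropyran in which the ring enforces the cis C12=C13 geometry and holds C1. The forward ring opening must not isomerise the Z-enal that forms transiently.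

20 ⇒ 16 + 19. The C1–C14 and O–C11 bonds are cut in a hetero-Diels–Alder sense. This sets C1 by catalyst control and leads to two four- and five-carbon pieces, 16 (from 15) and 19 (from 17 through 18). The catalyst must select the carbonyl group of the ynal, one of its faces and the endo mode.

14 ⇒ 13. The C8=C9 bond is cut to an aldehyde and an α-iodo ylide. The forward olefination must place iodine cis to the chain.

13 ⇒ 12 ⇒ 11 ⇒ 10 ⇒ 8. These are oxidation-state and acyl adjustments. A free C15 hydroxyl would trap the C8 aldehyde as a lactol, and an acetate would not survive the strong base needed for the alkyne. The C15 acetate is therefore introduced on the diol after the alkyne is made, and the primary position is then released and oxidised.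

8 ⇒ 5 ⇒ 3 ⇒ 1. The methyl alkyne is traced to a methyl ketone (the ketone carbon becomes C3). Ketone and aldehyde come from cleavage of the ring olefin of 3, with the tertiary hydroxyl and the aldehyde masked together as a cyclic acetal. 3 comes from 1 by hydration of the isopropenyl group. The stereocentre of 1 becomes C6 and is never touched.

## Other disconnections considered

Alternative 1: The cut runs through C1–C14 and O–C11 with the C2=C3 olefin already present. The aldehyde of the acyclic E-enal A1 (C1–C9, vinyl iodide at C9, C15 oxygen silylated) would react with diene 19 under a chiral tridentate Schiff-base CrCl complex (trivalent chromium) in a hetero-Diels–Alder reaction to give the cis dihydropyran A2.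
- In favour: the E-olefin comes from ordinary olefination of the limonene-derived methyl ketone, so the ketone methyl becomes the C3 methyl and no alkyne editing follows ring formation. On atom economy at C3 and on the length of the endgame this plan is the better one.
- Equal: the cycloaddition is the same reaction type that gives 20 in the chosen route, so control of C1 and of the cis C12=C13 unit is the same.
- Against: the key step closes only the heterocycle, and the 14-membered ring still needs a separate high-dilution closure. A2 has a C1–O bond that is allylic on one side and part of an allylic acetal on the other, and it must pass through acetal hydrolysis, epoxidation, oxidation and methylenation. E-selective olefination of a methyl ketone to a trisubstituted enal usually needs isomer separation. An enal is a weaker heterodienophile than an ynal and offers its C=C as a competing site.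
- Step economy: the total count would be similar, but the sequence is more linear.

Alternative 2: The cut is at C10–C11 inside a temporary ring. The 2-methylidene-1,3-dioxepane A3 (ketene acetal of the C8/C15 diol with an isopropenyl group on C8) would undergo a thermal Claisen rearrangement to the nine-membered lactone A4, forming C10–C11 and the C8=C9 olefin.
- In favour: the Z geometry is enforced by the cyclic transition state, whereas the iodo-olefination of step 8 only favours it kinetically. On control of the C8=C9 geometry this plan is the better one. The pericyclic step is also mechanistically robust.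
- Against: A4 contains neither C13 nor C14 and none of the rings of the target. Its lactone carbonyl (C12) would still have to be turned into the epoxide CH by adding a two-carbon unit, building the epoxide without an allylic alcohol handle, and then closing the macrocycle. A3 needs its own multistep preparation.
- Comparison: it solves one of the four structural problems at a clearly higher step count.

Alternative 3: The cut is at C9–C10 as the ring-closing event. The seco compound A5 (vinyl epoxide, Z-vinyl iodide, E-C2=C3 olefin, both oxygens silylated) would be hydroborated with 9-BBN at the vinyl group and closed with Pd(dppf)Cl2, AsPh3 and Cs2CO3 to the macrocycle A6.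
- Equal: it forms the same bond by the same reaction as step 19, so mechanism and retention of the Z geometry are the same.
- In favour: A6 already contains every carbon and both olefins, so the steps after ring closure are only deprotection and acylation. On the number of steps after ring closure this plan is the better one.
- Against: the coupling must run at high dilution, where the alkenylpalladium intermediate is long-lived and the borate stays close to the epoxide. A5 must be built linearly with C1 and the E-olefin set beforehand, as in alternative 1. The tertiary C15 hydroxyl would have to be acetylated late, next to the epoxide.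
- Comparison: the chosen plan runs the same coupling intermolecularly at normal concentration and leaves the entropically hard ring closure to a reaction driven by loss of a volatile alkyne.

Key step: step 20

Remark on the structures: read from the target, C1 is S, C6 is R and the epoxide is cis with 12S,13R; the seco diyne 29 and the cycloalkyne 30 carry exactly these configurations, and (R)-limonene maps onto C6 without inversion, so no structure needed correction.

Assumption: the (1S,2R)-aminoindanol-derived CrCl Schiff-base complex is taken to deliver the (2R,6S) adduct 20, by analogy with aliphatic aldehydes; if but-2-ynal showed the opposite facial preference, the enantiomeric complex would be used with nothing else changed.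

## Route

Step 1
Reactants: 1 (R)-limonene
Product: 3 (R)-α-terpineol, via organomercurial acetate 2 (not isolated)
Conditions: Hg(OAc)2, THF/H2O, rt; then aq. NaOH, NaBH4, 0 °C
Reagents that add atoms: water, O
Why: Oxymercuration–demercuration (Markovnikov hydration); the unhindered 1,1-disubstituted isopropenyl olefin is mercurated faster than the trisubstituted ring olefin, and NaBH4 replaces mercury by hydrogen. The stereocentre (later C6) is not involved.

Step 2
Reactants: 3 (R)-α-terpineol
Product: 5 4-[(3R)-5-methoxy-2,2-dimethyloxolan-3-yl]butan-2-one (anomer mixture), via keto lactol 4 (not isolated)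
Conditions: O3, CH2Cl2/MeOH, −78 °C; Me2S, −78 °C → rt; then PPTS (cat.), MeOH, rt
Reagents that add atoms: ozone, [O-][O+]=O; methanol, CO
Why: Ozonolysis of the ring olefin gives a methyl ketone (later C3) and an aldehyde (later C8); the tertiary hydroxyl captures the aldehyde as a five-membered lactol, and acid-catalysed acetalisation converts it to the methyl acetal. This masks aldehyde and tertiary alcohol in one base-stable group.

Step 3
Reactants: 5 4-[(3R)-5-methoxy-2,2-dimethyloxolan-3-yl]butan-2-one
Product: 8 (3R)-5-methoxy-2,2-dimethyl-3-(pent-3-yn-1-yl)oxolane, via enol phosphate 6 (not isolated), via lithium acetylide 7 (not isolated)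
Conditions: LiN(iPr)2 (1.1 equiv), THF, −78 °C; ClP(O)(OEt)2, −78 °C → rt; LiN(iPr)2 (2.4 equiv), −78 °C → rt; MeI, DMPU, 0 °C → rt
Reagents that add atoms: iodomethane, CI
Why: Methyl ketone-to-alkyne conversion through the kinetic (terminal) enol phosphate, elimination to the lithium acetylide and C-methylation. The cyclic acetal offers no acidic or electrophilic site to the amide base.

Step 4
Reactants: 8 (3R)-5-methoxy-2,2-dimethyl-3-(pent-3-yn-1-yl)oxolane
Product: 10 (3R)-3-(2-hydroxypropan-2-yl)oct-6-yn-1-ol, via lactol 9 (not isolated)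
Conditions: 1 M aq. HCl, THF, rt; NaHCO3; then NaBH4, MeOH, 0 °C
Reagents that add atoms: water, O
Why: Acetal hydrolysis gives the lactol, and NaBH4 reduces its open hydroxy aldehyde form to the 1,4-diol. The stereocentre is untouched.

Step 5
Reactants: 10 (3R)-3-(2-hydroxypropan-2-yl)oct-6-yn-1-ol
Product: 11 (3R)-3-(2-acetoxypropan-2-yl)oct-6-yn-1-yl acetate
Conditions: Ac2O, Et3N, DMAP (1 equiv), CH2Cl2, 40 °C
Reagents that add atoms: acetic anhydride, CC(=O)OC(C)=O
Why: DMAP-catalysed acylation; with excess anhydride and gentle warming the hindered tertiary alcohol is esterified together with the primary one. The C15 acetate of the target is thus installed while the molecule has no sensitive group.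

Step 6
Reactants: 11 (3R)-3-(2-acetoxypropan-2-yl)oct-6-yn-1-yl acetate
Product: 12 2-[(3R)-1-hydroxyoct-6-yn-3-yl]propan-2-yl acetate
Conditions: K2CO3, MeOH, 0 °C
Reagents that add atoms: none
Why: Base-catalysed transesterification is much faster at the unhindered primary acetate than at the tertiary one, so only the primary hydroxyl is released.

Step 7
Reactants: 12 2-[(3R)-1-hydroxyoct-6-yn-3-yl]propan-2-yl acetate
Product: 13 2-[(3R)-1-oxooct-6-yn-3-yl]propan-2-yl acetate
Conditions: Dess–Martin periodinane, NaHCO3, CH2Cl2, 0 °C → rt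
Reagents that add atoms: none
Why: Dess–Martin oxidation of the primary alcohol; with the tertiary oxygen acetylated, the aldehyde stays open-chain and cannot close to a lactol.

Step 8
Reactants: 13 2-[(3R)-1-oxooct-6-yn-3-yl]propan-2-yl acetate
Product: 14 2-[(2Z,5R)-2-iododec-2-en-8-yn-5-yl]propan-2-yl acetate
Conditions: [Ph3PEt]I, n-BuLi, THF, rt; I2, −78 °C; NaN(SiMe3)2, −20 °C; then 13, −78 °C → −20 °C
Reagents that add atoms: (1-iodoethylidene)triphenylphosphorane (made in the flask), CC(I)=P(c1ccccc1)(c1ccccc1)c1ccccc1
Why: Stork–Zhao-type Wittig olefination with the α-iodo ylide; kinetic oxaphosphetane formation places iodine cis to the chain and gives the (Z)-2-iodo-2-alkene. Low temperature avoids dehydroiodination and attack on the acetate.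

Step 9
Reactants: 15 but-2-yn-1-ol
Product: 16 but-2-ynal
Conditions: MnO2 (activated, excess), CH2Cl2, rt; filtered, used as a concentrated solution
Reagents that add atoms: none
Why: MnO2 oxidises propargylic alcohols to ynals without over-oxidation; the volatile aldehyde is not isolated neat.

Step 10
Reactants: 17 3-methylbut-2-enal
Product: 18 1,1-dimethoxy-3-methylbut-2-ene
Conditions: HC(OMe)3, MeOH, NH4NO3 (cat.), rt
Reagents that add atoms: trimethyl orthoformate, COC(OC)OC
Why: Acid-catalysed acetalisation with the orthoformate as methoxy donor and water scavenger.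

Step 11
Reactants: 18 1,1-dimethoxy-3-methylbut-2-ene
Product: 19 (E)-1-methoxy-3-methylbuta-1,3-diene
Conditions: Me3SiOTf, iPr2NEt, CH2Cl2, −20 °C → rt; distillation
Reagents that add atoms: none
Why: Silyl triflate/amine-promoted 1,4-elimination of methanol from the allylic acetal through its oxocarbenium ion gives the 1-methoxy diene. Only the E isomer enters the cycloaddition, so any Z isomer is an inert spectator.

Step 12
Reactants: 16 but-2-ynal; 19 (E)-1-methoxy-3-methylbuta-1,3-diene
Product: 20 (2R,6S)-2-methoxy-4-methyl-6-(prop-1-yn-1-yl)-5,6-dihydro-2H-pyran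
Conditions: CrCl(L) (cat.; L = dianion of the Schiff base of 3-(1-adamantyl)-2-hydroxy-5-methylbenzaldehyde and (1S,2R)-1-aminoindan-2-ol), 4 Å MS, t-BuOMe, 0 °C → rt
Reagents that add atoms: none
Why: Catalytic asymmetric hetero-Diels–Alder reaction; the Lewis-acidic chromium activates the carbonyl group (not the alkyne) as heterodienophile, endo approach gives the cis-2,6 adduct, and the chiral ligand shields one carbonyl face, which sets C1 as S. The ring fixes the future C12=C13 olefin as cis.

Step 13
Reactants: 20 (2R,6S)-2-methoxy-4-methyl-6-(prop-1-yn-1-yl)-5,6-dihydro-2H-pyran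
Product: 22 (2Z,5S)-3-methyloct-2-en-6-yne-1,5-diol, via lactol 21 (not isolated)
Conditions: 0.5 M aq. HCl, THF, 0 °C; NaHCO3; then NaBH4, CeCl3·7H2O, MeOH, −20 °C
Reagents that add atoms: water, O
Why: Mild hydrolysis of the allylic acetal gives the lactol, whose open form is the Z-enal; Luche 1,2-reduction captures it as the Z-allylic alcohol before it can isomerise. C1 is not involved.

Step 14
Reactants: 22 (2Z,5S)-3-methyloct-2-en-6-yne-1,5-diol
Product: 23 (2Z,5S)-3-methyl-1,5-bis(triethylsilyloxy)oct-2-en-6-yne
Conditions: Et3SiCl (2.5 equiv), imidazole, DMAP (cat.), CH2Cl2, 0 °C → rt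
Reagents that add atoms: chlorotriethylsilane, CC[Si](Cl)(CC)CC
Why: Exhaustive silylation of both hydroxyls; it is needed because the secondary hydroxyl cannot be silylated selectively in the presence of the primary one.

Step 15
Reactants: 23 (2Z,5S)-3-methyl-1,5-bis(triethylsilyloxy)oct-2-en-6-yne
Product: 24 (2Z,5S)-3-methyl-5-(triethylsilyloxy)oct-2-en-6-yn-1-ol
Conditions: PPTS (cat.), MeOH/CH2Cl2, −10 °C
Reagents that add atoms: none
Why: Acid-catalysed methanolysis cleaves the unhindered primary silyl ether much faster than the secondary propargylic one, which releases the allylic alcohol for the directed epoxidation.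

Step 16
Reactants: 24 (2Z,5S)-3-methyl-5-(triethylsilyloxy)oct-2-en-6-yn-1-ol
Product: 25 [(2S,3R)-3-methyl-3-[(2S)-2-(triethylsilyloxy)pent-3-yn-1-yl]oxiran-2-yl]methanol
Conditions: Ti(OiPr)4, L-(+)-diisopropyl tartrate, t-BuOOH, 4 Å MS, CH2Cl2, −20 °C
Reagents that add atoms: tert-butyl hydroperoxide, CC(C)(C)OO
Why: Sharpless asymmetric epoxidation; the titanium tartrate binds the allylic alcohol, and L-(+)-tartrate delivers oxygen to the face that gives the (2S,3R) epoxide of a Z-trisubstituted allylic alcohol, i.e. 12S,13R. Reagent control overrides the remote C1 centre, and the cis relation of C11 and C14 is carried over from the olefin.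

Step 17
Reactants: 25 [(2S,3R)-3-methyl-3-[(2S)-2-(triethylsilyloxy)pent-3-yn-1-yl]oxiran-2-yl]methanol
Product: 26 (2R,3R)-3-methyl-3-[(2S)-2-(triethylsilyloxy)pent-3-yn-1-yl]oxirane-2-carbaldehyde
Conditions: Dess–Martin periodinane, NaHCO3, CH2Cl2, 0 °C
Reagents that add atoms: none
Why: Buffered Dess–Martin oxidation gives the α,β-epoxy aldehyde without opening the epoxide; the change of descriptor at the oxirane CH is only a change of priorities. The aldehyde is used directly.

Step 18
Reactants: 26 (2R,3R)-3-methyl-3-[(2S)-2-(triethylsilyloxy)pent-3-yn-1-yl]oxirane-2-carbaldehyde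
Product: 27 (2R,3S)-3-ethenyl-2-methyl-2-[(2S)-2-(triethylsilyloxy)pent-3-yn-1-yl]oxirane
Conditions: [Ph3PMe]Br, KN(SiMe3)2, THF, 0 °C; then 26, −78 °C → 0 °C
Reagents that add atoms: methylidenetriphenylphosphorane (made in the flask), C=P(c1ccccc1)(c1ccccc1)c1ccccc1
Why: Wittig methylenation with a salt-free ylide adds C10; the epoxide and the silyl ether are inert to the non-nucleophilic, low-temperature conditions.

Step 19
Reactants: 27 (2R,3S)-3-ethenyl-2-methyl-2-[(2S)-2-(triethylsilyloxy)pent-3-yn-1-yl]oxirane; 14 2-[(2Z,5R)-2-iododec-2-en-8-yn-5-yl]propan-2-yl acetate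
Product: 29 2-[(6R,8Z)-9-methyl-11-[(2S,3R)-3-methyl-3-[(2S)-2-(triethylsilyloxy)pent-3-yn-1-yl]oxiran-2-yl]undec-8-en-2-yn-6-yl]propan-2-yl acetate (seco diyne), via alkylborane 28 (not isolated)
Conditions: 27, 9-BBN, THF, 0 °C → rt; then 14, Pd(dppf)Cl2 (cat.), AsPh3, Cs2CO3, DMF/THF/H2O, rt
Reagents that add atoms: none
Why: 9-BBN hydroborates the monosubstituted vinyl group anti-Markovnikov much faster than the internal alkyne; B-alkyl Suzuki–Miyaura coupling with the alkenyl iodide then forms C9–C10 with retention of the Z geometry. Room temperature and carbonate base spare the epoxide, the acetate and the silyl ether.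

Step 20
Reactants: 29 seco diyne
Product: 30 (1S,6R,8Z,12S,13R)-6-(2-acetoxypropan-2-yl)-12,13-epoxy-9,13-dimethyl-1-(triethylsilyloxy)cyclotetradec-8-en-2-yne (ring numbering of the target)
Conditions: Mo(≡CC6H4OMe-4)(OSiPh3)3 (cat.), 5 Å MS, toluene (ca. 2 mM), rt → 60 °C
Reagents that add atoms: none
Why: Ring-closing alkyne metathesis: the alkylidyne (hexavalent molybdenum) adds to one propynyl group in a [2+2] sense to a metallacyclobutadiene, cycloreversion puts the chain on the metal, and the same sequence at the second propynyl group forms C2≡C3 and releases but-2-yne, which the 5 Å sieves absorb so that the equilibrium is pulled to the ring. The closest known reaction type is the macrocyclisation of methyl-capped α,ω-diynes with molybdenum alkylidyne tris(silanolate) catalysts. The 14-membered carbocycle is closed end to end as a macrocyclisation; a ring of this size holds the linear C1–C2≡C3–C4 unit without strain, and the Z-olefin and the cis-epoxide supply the turns. No stereocentre is formed or touched. The step needs selectivity for alkynes over the C8=C9 olefin, which is intrinsic to alkylidynes, and for ring closure over oligomerisation, which dilution and removal of but-2-yne secure. The substrate has no protic group (C1 is silylated), both alkynes are methyl-capped so that no terminal alkyne polymerises, and the bulky silanolate ligands temper the Lewis acidity at the metal, so the epoxide, the ester and the silyl ether are tolerated.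

Step 21
Reactants: 30 cycloalkyne silyl ether
Product: 31 (1S,6R,8Z,12S,13R)-6-(2-acetoxypropan-2-yl)-12,13-epoxy-9,13-dimethylcyclotetradec-8-en-2-yn-1-ol
Conditions: Bu4NF, AcOH, THF, 0 °C
Reagents that add atoms: none
Why: Fluoride cleavage of the silyl ether, buffered with acetic acid so that the acetate and the epoxide see neither strong base nor acid.

Step 22
Reactants: 31 cyclic propargylic alcohol
Product: 32 (1S,2Z,6R,8Z,12S,13R)-6-(2-acetoxypropan-2-yl)-12,13-epoxy-9,13-dimethyl-3-(triethylsilyl)cyclotetradeca-2,8-dien-1-ol
Conditions: Et3SiH, [Cp*Ru(MeCN)3]PF6 (cat.), CH2Cl2, 0 °C → rt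
Reagents that add atoms: triethylsilane, CC[SiH](CC)CC
Why: Ruthenium-catalysed trans-hydrosilylation; the cationic Cp*Ru fragment adds H and Si anti across the alkyne, and with a free propargylic hydroxyl silicon goes to the distal carbon C3 and hydrogen to C2. Silicon therefore lies cis to C1, which is the geometry the C3 methyl needs.

Step 23
Reactants: 32 cyclic (Z)-alkenylsilane
Product: 33 (1S,2Z,6R,8Z,12S,13R)-6-(2-acetoxypropan-2-yl)-12,13-epoxy-3-iodo-9,13-dimethylcyclotetradeca-2,8-dien-1-ol
Conditions: N-iodosuccinimide, 2,6-lutidine, (CF3)2CHOH, 0 °C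
Reagents that add atoms: N-iodosuccinimide, O=C1CCC(=O)N1I
Why: Electrophilic ipso-iododesilylation through a β-silyl-stabilised cation proceeds with retention in the fluorinated alcohol; lutidine buffers the medium for the epoxide.

Step 24
Reactants: 33 cyclic (Z)-alkenyl iodide
Product: 34 (1S,2E,6R,8Z,12S,13R)-6-(2-acetoxypropan-2-yl)-12,13-epoxy-3,9,13-trimethylcyclotetradeca-2,8-dien-1-ol
Conditions: Me2Zn, Pd(PPh3)4 (cat.), THF, 0 °C → rt
Reagents that add atoms: dimethylzinc, C[Zn]C
Why: Negishi coupling; oxidative addition of zerovalent palladium to the alkenyl iodide, transmetalation and reductive elimination occur with retention and give the E-olefin. The free hydroxyl is only converted to its zinc alkoxide, and no allylic ester is present to ionise.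

Step 25
Reactants: 34 cyclic allylic alcohol
Product: 35 (1S,2E,6R,8Z,12S,13R)-6-(2-acetoxypropan-2-yl)-12,13-epoxy-3,9,13-trimethylcyclotetradeca-2,8-dien-1-yl acetate (target)
Conditions: Ac2O, pyridine, DMAP (cat.), CH2Cl2, 0 °C → rt
Reagents that add atoms: acetic anhydride, CC(=O)OC(C)=O
Why: Base-mediated acetylation of the secondary allylic alcohol with retention at C1; no acid is present that could open the epoxide or ionise the allylic ester.

## Compound list

1 | (R)-limonene | CC1=CC[C@@H](CC1)C(C)=C | starting material
2 | [2-hydroxy-2-[(1R)-4-methylcyclohex-3-en-1-yl]propyl]mercury acetate (carbinol epimers) | CC1=CC[C@@H](CC1)C(C)(O)C[Hg]OC(C)=O | intermediate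
3 | (R)-α-terpineol, 2-[(1R)-4-methylcyclohex-3-en-1-yl]propan-2-ol | CC1=CC[C@@H](CC1)C(C)(C)O | intermediate
4 | 4-[(3R)-5-hydroxy-2,2-dimethyloxolan-3-yl]butan-2-one (anomer mixture) | OC1C[C@@H](CCC(C)=O)C(C)(C)O1 | intermediate
5 | 4-[(3R)-5-methoxy-2,2-dimethyloxolan-3-yl]butan-2-one (anomer mixture) | COC1C[C@@H](CCC(C)=O)C(C)(C)O1 | intermediate
6 | diethyl 4-[(3R)-5-methoxy-2,2-dimethyloxolan-3-yl]but-1-en-2-yl phosphate | COC1C[C@@H](CCC(=C)OP(=O)(OCC)OCC)C(C)(C)O1 | intermediate
7 | lithium 4-[(3R)-5-methoxy-2,2-dimethyloxolan-3-yl]but-1-yn-1-ide | COC1C[C@@H](CCC#C[Li])C(C)(C)O1 | intermediate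
8 | (3R)-5-methoxy-2,2-dimethyl-3-(pent-3-yn-1-yl)oxolane (anomer mixture) | COC1C[C@@H](CCC#CC)C(C)(C)O1 | intermediate
9 | (4R)-5,5-dimethyl-4-(pent-3-yn-1-yl)oxolan-2-ol (anomer mixture) | OC1C[C@@H](CCC#CC)C(C)(C)O1 | intermediate
10 | (3R)-3-(2-hydroxypropan-2-yl)oct-6-yn-1-ol | OCC[C@@H](CCC#CC)C(C)(C)O | intermediate
11 | (3R)-3-(2-acetoxypropan-2-yl)oct-6-yn-1-yl acetate | CC(=O)OCC[C@@H](CCC#CC)C(C)(C)OC(C)=O | intermediate
12 | 2-[(3R)-1-hydroxyoct-6-yn-3-yl]propan-2-yl acetate | OCC[C@@H](CCC#CC)C(C)(C)OC(C)=O | intermediate
13 | 2-[(3R)-1-oxooct-6-yn-3-yl]propan-2-yl acetate | O=CC[C@@H](CCC#CC)C(C)(C)OC(C)=O | intermediate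
14 | 2-[(2Z,5R)-2-iododec-2-en-8-yn-5-yl]propan-2-yl acetate | C/C(I)=C/C[C@@H](CCC#CC)C(C)(C)OC(C)=O | intermediate
15 | but-2-yn-1-ol | CC#CCO | starting material
16 | but-2-ynal | CC#CC=O | intermediate
17 | 3-methylbut-2-enal | CC(C)=CC=O | starting material
18 | 1,1-dimethoxy-3-methylbut-2-ene | COC(OC)C=C(C)C | intermediate
19 | (E)-1-methoxy-3-methylbuta-1,3-diene | CO/C=C/C(C)=C | intermediate
20 | (2R,6S)-2-methoxy-4-methyl-6-(prop-1-yn-1-yl)-5,6-dihydro-2H-pyran | CO[C@H]1C=C(C)C[C@H](O1)C#CC | intermediate
21 | (6S)-4-methyl-6-(prop-1-yn-1-yl)-5,6-dihydro-2H-pyran-2-ol (anomer mixture) | OC1C=C(C)C[C@H](O1)C#CC | intermediate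
22 | (2Z,5S)-3-methyloct-2-en-6-yne-1,5-diol | OC/C=C(/C)C[C@H](O)C#CC | intermediate
23 | (2Z,5S)-3-methyl-1,5-bis(triethylsilyloxy)oct-2-en-6-yne | CC[Si](CC)(CC)OC/C=C(/C)C[C@H](O[Si](CC)(CC)CC)C#CC | intermediate
24 | (2Z,5S)-3-methyl-5-(triethylsilyloxy)oct-2-en-6-yn-1-ol | OC/C=C(/C)C[C@H](O[Si](CC)(CC)CC)C#CC | intermediate
25 | [(2S,3R)-3-methyl-3-[(2S)-2-(triethylsilyloxy)pent-3-yn-1-yl]oxiran-2-yl]methanol | OC[C@@H]1O[C@]1(C)C[C@H](O[Si](CC)(CC)CC)C#CC | intermediate
26 | (2R,3R)-3-methyl-3-[(2S)-2-(triethylsilyloxy)pent-3-yn-1-yl]oxirane-2-carbaldehyde | O=C[C@@H]1O[C@]1(C)C[C@H](O[Si](CC)(CC)CC)C#CC | intermediate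
27 | (2R,3S)-3-ethenyl-2-methyl-2-[(2S)-2-(triethylsilyloxy)pent-3-yn-1-yl]oxirane | C=C[C@@H]1O[C@]1(C)C[C@H](O[Si](CC)(CC)CC)C#CC | intermediate
28 | 9-{2-[(2S,3R)-3-methyl-3-[(2S)-2-(triethylsilyloxy)pent-3-yn-1-yl]oxiran-2-yl]ethyl}-9-borabicyclo[3.3.1]nonane | B1(CC[C@@H]3O[C@]3(C)C[C@H](O[Si](CC)(CC)CC)C#CC)C2CCCC1CCC2 | intermediate
29 | 2-[(6R,8Z)-9-methyl-11-[(2S,3R)-3-methyl-3-[(2S)-2-(triethylsilyloxy)pent-3-yn-1-yl]oxiran-2-yl]undec-8-en-2-yn-6-yl]propan-2-yl acetate (seco diyne) | CC#CCC[C@@H](C(C)(C)OC(C)=O)C/C=C(/C)CC[C@@H]1O[C@]1(C)C[C@H](O[Si](CC)(CC)CC)C#CC | intermediate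
30 | (1S,6R,8Z,12S,13R)-6-(2-acetoxypropan-2-yl)-12,13-epoxy-9,13-dimethyl-1-(triethylsilyloxy)cyclotetradec-8-en-2-yne | CC[Si](CC)(CC)O[C@@H]1C#CCC[C@@H](C(C)(C)OC(C)=O)C/C=C(/C)CC[C@@H]2O[C@]2(C)C1 | intermediate
31 | (1S,6R,8Z,12S,13R)-6-(2-acetoxypropan-2-yl)-12,13-epoxy-9,13-dimethylcyclotetradec-8-en-2-yn-1-ol | O[C@@H]1C#CCC[C@@H](C(C)(C)OC(C)=O)C/C=C(/C)CC[C@@H]2O[C@]2(C)C1 | intermediate
32 | (1S,2Z,6R,8Z,12S,13R)-6-(2-acetoxypropan-2-yl)-12,13-epoxy-9,13-dimethyl-3-(triethylsilyl)cyclotetradeca-2,8-dien-1-ol | O[C@@H]1/C=C(\[Si](CC)(CC)CC)CC[C@@H](C(C)(C)OC(C)=O)C/C=C(/C)CC[C@@H]2O[C@]2(C)C1 | intermediate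
33 | (1S,2Z,6R,8Z,12S,13R)-6-(2-acetoxypropan-2-yl)-12,13-epoxy-3-iodo-9,13-dimethylcyclotetradeca-2,8-dien-1-ol | O[C@@H]1/C=C(\I)CC[C@@H](C(C)(C)OC(C)=O)C/C=C(/C)CC[C@@H]2O[C@]2(C)C1 | intermediate
34 | (1S,2E,6R,8Z,12S,13R)-6-(2-acetoxypropan-2-yl)-12,13-epoxy-3,9,13-trimethylcyclotetradeca-2,8-dien-1-ol | O[C@@H]1/C=C(\C)CC[C@@H](C(C)(C)OC(C)=O)C/C=C(/C)CC[C@@H]2O[C@]2(C)C1 | intermediate
35 | (1S,2E,6R,8Z,12S,13R)-6-(2-acetoxypropan-2-yl)-12,13-epoxy-3,9,13-trimethylcyclotetradeca-2,8-dien-1-yl acetate | CC(=O)O[C@@H]1/C=C(\C)CC[C@@H](C(C)(C)OC(C)=O)C/C=C(/C)CC[C@@H]2O[C@]2(C)C1 | target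

## Step count and least certain steps

Total step count: 25 (steps 1–8 for 14, steps 9–18 for 27, steps 19–25 for union, ring closure and endgame).
Longest linear sequence: 16 steps, from 17 through steps 10–25. From 1 or from 15 it is 15 steps.

Step 20 (key step). The most likely failure is intermolecular metathesis outrunning ring closure, so that oligomers grow. A second is slow turnover because the silyl ether crowds the C1 alkyne, or because traces of water or the epoxide use up the alkylidyne. The fallback closes the ring at C9–C10 instead and forms C2≡C3 between the fragments. It sets out from 14 and 27. Alkyne cross-metathesis of the two propynyl groups with the same molybdenum catalyst at normal concentration, with 14 in excess and the homodimers recycled, would give the acyclic enyne iodide F1. 9-BBN would hydroborate its vinyl group to the alkylborane F2, and Pd(dppf)Cl2, AsPh3 and Cs2CO3 at high dilution would close the ring by intramolecular Suzuki–Miyaura coupling. The route is rejoined at 30.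

Step 12. Facial discrimination may be poor for so small an ynal, its sense may be opposite to the one assumed, or the volatile aldehyde may oligomerise or react at the alkyne before the catalysed cycloaddition is complete. The fallback sets C1 by reduction instead. It sets out from 22 of whatever enantiomeric purity the cycloaddition has delivered. One equivalent of Et3SiCl at low temperature would silylate only the primary hydroxyl to give the primary silyl ether F3. MnO2 would oxidise the propargylic alcohol to the ynone F4. Noyori transfer hydrogenation with RuCl[(S,S)-TsDPEN](p-cymene) in iPrOH would give the (S)-propargylic alcohol F5. Silylation of the secondary hydroxyl rejoins the route at 23.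

Step 16. Z-Trisubstituted allylic alcohols are epoxidised slowly and with eroded face selectivity, and the long exposure to the titanium alkoxide and hydroperoxide may loosen the silyl ether. The fallback uses ring control instead of reagent control. It sets out from 20. CrO3/H2SO4 in acetone would oxidise the cyclic acetal to the unsaturated lactone F6. Weitz–Scheffer epoxidation (H2O2, NaOH, MeOH, 0 °C, then acidification) should add anti to the C6 propynyl group and give the epoxy lactone F7, which has the required relation between C1 and the epoxide. iBu2AlH at −78 °C would give the epoxy lactol F8. Methylenation with Ph3P=CH2 would open it to the hydroxy vinyl epoxide F9. Et3SiCl and imidazole rejoin the route at 27.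

Step 19. The borate formed on addition of base holds a nucleophilic carbon two atoms away from the epoxide. Closure onto the epoxide to a cyclopropylcarbinol, or slow transmetalation followed by protodeboronation, could take material away from the coupling. The fallback replaces the borate by an organozinc reagent. It sets out from 27. Hydroboration with 9-BBN and oxidation with NaBO3·4H2O would give the primary alcohol F10. I2, PPh3 and imidazole would give the iodide F11. Zn dust with LiCl in THF would give the alkylzinc iodide F12, and Negishi coupling with 14 under Pd(dppf)Cl2 rejoins the route at 29.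

Step 23. In the strongly ionising solvent the epoxide may open (solvolysis or attack by the C1 hydroxyl), the iodonium source may attack C8=C9, or the olefin geometry may erode through a long-lived cation. The fallback avoids the silane and the acidic medium. It sets out from 31. NaAlH2(OCH2CH2OMe)2 in THF at 0 °C would effect alkoxide-directed trans-hydroalumination with aluminium on C3, and I2 at −78 °C would give the iodo diol F13; the C15 acetate is lost to the hydride. Methylation with Me2Zn and Pd(PPh3)4 would give the diol F14. Double acetylation (Ac2O, Et3N, DMAP, 40 °C) rejoins the route at 35.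

## Further compounds

F1 | step 20 | 2-[(2Z,5R)-10-[(2S)-1-[(2R,3S)-3-ethenyl-2-methyloxiran-2-yl]-2-(triethylsilyloxy)]-2-iodo-dodec-2-en-8-yn-5-yl]propan-2-yl acetate type acyclic enyne iodide (C2≡C3 formed, vinyl epoxide and Z-alkenyl iodide intact) | C=C[C@@H]1O[C@]1(C)C[C@H](O[Si](CC)(CC)CC)C#CCC[C@@H](C(C)(C)OC(C)=O)C/C=C(/C)I
F2 | step 20 | B-alkyl-9-borabicyclo[3.3.1]nonane from hydroboration of the vinyl group of F1 | B1(CC[C@@H]3O[C@]3(C)C[C@H](O[Si](CC)(CC)CC)C#CCC[C@@H](C(C)(C)OC(C)=O)C/C=C(/C)I)C2CCCC1CCC2
F3 | step 12 | (2Z)-3-methyl-1-(triethylsilyloxy)oct-2-en-6-yn-5-ol (C5 not enantiopure) | CC[Si](CC)(CC)OC/C=C(/C)CC(O)C#CC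
F4 | step 12 | (6Z)-6-methyl-8-(triethylsilyloxy)oct-6-en-2-yn-4-one | CC[Si](CC)(CC)OC/C=C(/C)CC(=O)C#CC
F5 | step 12 | (2Z,5S)-3-methyl-1-(triethylsilyloxy)oct-2-en-6-yn-5-ol | CC[Si](CC)(CC)OC/C=C(/C)C[C@H](O)C#CC
F6 | step 16 | (6S)-4-methyl-6-(prop-1-yn-1-yl)-5,6-dihydro-2H-pyran-2-one | O=C1C=C(C)C[C@H](O1)C#CC
F7 | step 16 | (3R,4R,6S)-3,4-epoxy-4-methyl-6-(prop-1-yn-1-yl)oxan-2-one | O=C1[C@@H]2O[C@]2(C)C[C@H](O1)C#CC
F8 | step 16 | (3R,4R,6S)-3,4-epoxy-4-methyl-6-(prop-1-yn-1-yl)oxan-2-ol (anomer mixture) | OC1[C@@H]2O[C@]2(C)C[C@H](O1)C#CC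
F9 | step 16 | (2S)-1-[(2R,3S)-3-ethenyl-2-methyloxiran-2-yl]pent-3-yn-2-ol | C=C[C@@H]1O[C@]1(C)C[C@H](O)C#CC
F10 | step 19 | 2-[(2S,3R)-3-methyl-3-[(2S)-2-(triethylsilyloxy)pent-3-yn-1-yl]oxiran-2-yl]ethan-1-ol | OCC[C@@H]1O[C@]1(C)C[C@H](O[Si](CC)(CC)CC)C#CC
F11 | step 19 | (2R,3S)-3-(2-iodoethyl)-2-methyl-2-[(2S)-2-(triethylsilyloxy)pent-3-yn-1-yl]oxirane | ICC[C@@H]1O[C@]1(C)C[C@H](O[Si](CC)(CC)CC)C#CC
F12 | step 19 | {2-[(2S,3R)-3-methyl-3-[(2S)-2-(triethylsilyloxy)pent-3-yn-1-yl]oxiran-2-yl]ethyl}zinc iodide | I[Zn]CC[C@@H]1O[C@]1(C)C[C@H](O[Si](CC)(CC)CC)C#CC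
F13 | step 23 | (1S,2Z,6R,8Z,12S,13R)-12,13-epoxy-6-(2-hydroxypropan-2-yl)-3-iodo-9,13-dimethylcyclotetradeca-2,8-dien-1-ol | O[C@@H]1/C=C(\I)CC[C@@H](C(C)(C)O)C/C=C(/C)CC[C@@H]2O[C@]2(C)C1
F14 | step 23 | (1S,2E,6R,8Z,12S,13R)-12,13-epoxy-6-(2-hydroxypropan-2-yl)-3,9,13-trimethylcyclotetradeca-2,8-dien-1-ol | O[C@@H]1/C=C(\C)CC[C@@H](C(C)(C)O)C/C=C(/C)CC[C@@H]2O[C@]2(C)C1
A1 | alternative 1 | (2E,6R,8Z)-9-iodo-3-methyl-6-[2-(triethylsilyloxy)propan-2-yl]deca-2,8-dienal | O=C/C=C(\C)CC[C@@H](C(C)(C)O[Si](CC)(CC)CC)C/C=C(/C)I
A2 | alternative 1 | (2R,6S)-6-[(1E,5R,7Z)-8-iodo-2-methyl-5-[2-(triethylsilyloxy)propan-2-yl]nona-1,7-dien-1-yl]-2-methoxy-4-methyl-5,6-dihydro-2H-pyran (cis) | CO[C@H]1C=C(C)C[C@H](O1)/C=C(\C)CC[C@@H](C(C)(C)O[Si](CC)(CC)CC)C/C=C(/C)I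
A3 | alternative 2 | (5R)-5-[(3E)-5-(tert-butyldimethylsilyloxy)-3-methylpent-3-en-1-yl]-4,4-dimethyl-2-methylidene-7-(prop-1-en-2-yl)-1,3-dioxepane (either C7 epimer) | C=C1OC(C(C)=C)C[C@@H](CC/C(C)=C/CO[Si](C)(C)C(C)(C)C)C(C)(C)O1
A4 | alternative 2 | (5Z,8R)-8-[(3E)-5-(tert-butyldimethylsilyloxy)-3-methylpent-3-en-1-yl]-5,9,9-trimethyl-1-oxacyclonon-5-en-2-one | O=C1CC/C(C)=C\C[C@@H](CC/C(C)=C/CO[Si](C)(C)C(C)(C)C)C(C)(C)O1
A5 | alternative 3 | tert-butyl{[(2S,3E,7R,9Z)-1-[(2R,3S)-3-ethenyl-2-methyloxiran-2-yl]-10-iodo-4-methyl-7-[2-(triethylsilyloxy)propan-2-yl]undeca-3,9-dien-2-yl]oxy}dimethylsilane | C=C[C@@H]1O[C@]1(C)C[C@H](O[Si](C)(C)C(C)(C)C)/C=C(\C)CC[C@@H](C(C)(C)O[Si](CC)(CC)CC)C/C=C(/C)I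
A6 | alternative 3 | (1S,2E,6R,8Z,12S,13R)-1-(tert-butyldimethylsilyloxy)-12,13-epoxy-3,9,13-trimethyl-6-[2-(triethylsilyloxy)propan-2-yl]cyclotetradeca-2,8-diene | CC(C)(C)[Si](C)(C)O[C@@H]1/C=C(\C)CC[C@@H](C(C)(C)O[Si](CC)(CC)CC)C/C=C(/C)CC[C@@H]2O[C@]2(C)C1
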